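**Plan**
1. Numbering: C1 = lactone C=O, C2=C3, C5 = ring CH–O, C7/C9/C11 = carbinols, C12–C26 = pentadecyl. The target is the all-syn (5S,7R,9R,11R) isomer.
2. Cuts: first O5–C1 and C2=C3 (lactonisation of a Z-enoate made from a C3 aldehyde), then C7–C8, then C12–C13 and C6–C7 (two openings of one epoxide). The last cut is the allyl–CH2 bond of that epoxide (C9–C10 in the left half, C3–C4 in the right half).
3. Enabling feature: the syn-1,3-diol C7(OH)–C8H2–C9(OH). C8/C9 are the two carbons of a terminal alkene and can be carried as a primary/secondary 1,2-bis(boronic ester). C7, with its single oxygen, can arrive as an α-acyloxy lithium carbenoid, so one 1,2-metallate shift joins C8–C26 to C3–C7, sets C7 and leaves both carbinols as C–B bonds for a single oxidation.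
4. Forward: (S)-epichlorohydrin → (S)-2-allyloxirane 4 → left half 8 and right half 14 → union/oxidation to diol 18 → acetonide → C3 aldehyde → Z-enoate → acid release, which closes the only ring (δ-lactone, O5–C1) last.
5. Stereochemistry: C5 and C11 both stem from the one centre of (S)-epichlorohydrin; the same epoxide enantiomer serves twice because its CH2 becomes outer C12 on the left and inner C6 on the right. C9 is relayed from C11 by hydroxyl-directed diboration, C7 comes from (+)-sparteine, and C–B → C–O goes with retention.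

Key step: step 9

**Route**

Step 1
Reactants: 1 (S)-epichlorohydrin; 2 vinylmagnesium bromide
Product: 3 (S)-1-chloropent-4-en-2-ol
Conditions: CuI (10 mol %), THF, −78 → −30 °C
Reagents that add atoms: none
Why: Copper-catalysed Grignard opening of a terminal epoxide (SN2 at the unsubstituted ring carbon, faster than attack at CH2Cl) forms the allyl C–C bond without touching the stereocentre, which is carried over from 1.

Step 2
Reactants: 3 (S)-1-chloropent-4-en-2-ol
Product: 4 (S)-2-allyloxirane
Conditions: powdered NaOH, Et2O, rt; distil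
Reagents that add atoms: none
Why: Base-induced halohydrin ring closure (intramolecular Williamson reaction) moves the epoxide to the former CH2Cl carbon and breaks no bond at the stereocentre.

Step 3
Reactants: 4 (S)-2-allyloxirane; 5 tetradecylmagnesium chloride
Product: 6 (R)-nonadec-1-en-4-ol
Conditions: CuI (10 mol %), THF, −40 → 0 °C
Reagents that add atoms: none
Why: Copper-catalysed Grignard opening at the terminal epoxide carbon makes C12–C13 and releases the C11 hydroxyl, whose (R) configuration is that of 4 because the C–O bond at the stereocentre is kept.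

Step 4
Reactants: 6 (R)-nonadec-1-en-4-ol
Product: 7 (2S,4R)-1,2-bis(4,4,5,5-tetramethyl-1,3,2-dioxaborolan-2-yl)nonadecan-4-ol
Conditions: B2pin2, Cs2CO3 (30 mol %), MeOH, THF, 70 °C
Reagents that add atoms: bis(pinacolato)diboron, CC1(C)OB(OC1(C)C)B1OC(C)(C)C(C)(C)O1
Why: Alkoxide-catalysed hydroxyl-directed diboration of a homoallylic alcohol: the C11 alkoxide binds B2pin2 and hands both boron atoms to one alkene face through a chair-like cyclic transition state with the pentadecyl chain equatorial, which should set the new C9–B centre syn to C11–O.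

Step 5
Reactants: 7 (2S,4R)-1,2-bis(pinacolatoboryl)nonadecan-4-ol
Product: 8 tert-butyl{[(2S,4R)-1,2-bis(pinacolatoboryl)nonadecan-4-yl]oxy}dimethylsilane
Conditions: TBSCl, imidazole, DMF, rt
Reagents that add atoms: tert-butyldimethylsilyl chloride, CC(C)(C)[Si](C)(C)Cl
Why: Standard silylation of a secondary alcohol masks the acidic O–H before the organolithium step and leaves both pinacol boronic esters untouched.

Step 6
Reactants: 4 (S)-2-allyloxirane; 9 (chloromethyl)isopropoxydimethylsilane
Product: 12 (S)-hex-5-ene-1,3-diol, via silylmethyl Grignard reagent 10 (not isolated), via hydroxy silane 11 (not isolated)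
Conditions: 9, Mg, THF, reflux; then CuI (10 mol %), 4, −30 → 0 °C; crude 11: 30% H2O2, KF, KHCO3, THF/MeOH, rt
Reagents that add atoms: hydrogen peroxide, OO
Why: Copper-catalysed epoxide opening by a silylmethyl Grignard reagent (a hydroxymethyl anion equivalent) makes C6–C7, and Tamao oxidation of the crude alkoxysilane turns C7–Si into C7–OH, the C5 centre coming unchanged from 4.

Step 7
Reactants: 12 (S)-hex-5-ene-1,3-diol
Product: 13 (S)-3-hydroxyhex-5-en-1-yl 2,4,6-triisopropylbenzoate
Conditions: 2,4,6-iPr3C6H2CO2H, PPh3, DIAD, THF, 0 °C → rt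
Reagents that add atoms: 2,4,6-triisopropylbenzoic acid, CC(C)c1cc(C(C)C)c(C(=O)O)c(C(C)C)c1
Why: Mitsunobu esterification with a very hindered acid takes place at the primary C7 hydroxyl much faster than at the secondary C5 hydroxyl and installs the benzoate that later directs lithiation and serves as leaving group.

Step 8
Reactants: 13 (S)-3-hydroxyhex-5-en-1-yl 2,4,6-triisopropylbenzoate
Product: 14 (S)-3-(tert-butyldimethylsilyloxy)hex-5-en-1-yl 2,4,6-triisopropylbenzoate
Conditions: TBSCl, imidazole, DMF, rt
Reagents that add atoms: tert-butyldimethylsilyl chloride, CC(C)(C)[Si](C)(C)Cl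
Why: Standard silylation protects C5–OH against s-BuLi, a silyloxide being too poor a leaving group for 1,3-elimination from the later C7 anion.

Step 9
Reactants: 14 (S)-3-(tert-butyldimethylsilyloxy)hex-5-en-1-yl 2,4,6-triisopropylbenzoate; 8 tert-butyl{[(2S,4R)-1,2-bis(pinacolatoboryl)nonadecan-4-yl]oxy}dimethylsilane
Product: 18 (4S,6R,8S,10R)-4,10-bis(tert-butyldimethylsilyloxy)pentacos-1-ene-6,8-diol, via lithiated benzoate 15 (not isolated), via boronate complex 16 (not isolated), via 1,3-bis(boronic ester) 17 (not isolated)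
Conditions: 14 (1.3 equiv), s-BuLi, (+)-sparteine, Et2O, −78 °C, 5 h; 8 in Et2O, −78 °C, 2 h; then 35 °C, 16 h; then 30% H2O2, 2 M NaOH, THF, 0 °C → rt
Reagents that add atoms: hydrogen peroxide, OO
Why: s-BuLi/(+)-sparteine removes the pro-R hydrogen at C7, next to the benzoate oxygen of 14, to give the configurationally stable (R)-lithio benzoate 15, which adds with retention to the primary C8 boron of 8 to give boronate complex 16. On warming, C8 migrates from boron to C7 antiperiplanar to the leaving benzoate (stereospecific 1,2-metallate rearrangement, inversion at C7), which forms the C7–C8 bond and gives 17, and the oxidative work-up then replaces both C–B bonds by C–OH with retention. The closest known reaction type is the lithiation–borylation homologation of alkene-derived 1,2-bis(boronic esters) at the primary boron with sparteine-ligated lithiated benzoates or carbamates, followed by oxidation to 1,3-diols. No ring is closed. The new C7 centre is fixed by the chiral diamine (reagent control, relayed through two stereospecific events), while C9 keeps the configuration set in step 4 because its C–B bond is a spectator until the retentive oxidation, so the 7,9-syn relationship follows. The step needs site selectivity between the two boronic esters, which the steric gap between primary C8–B and secondary, β-branched C9–B secures, and it needs 15 to outlive side reactions, which −78 °C (no 5-exo carbolithiation of the alkene), the hindered aryl ester (no acyl attack) and the poor silyloxide leaving group (no 1,3-elimination) secure.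

Step 10
Reactants: 18 (4S,6R,8S,10R)-4,10-bis(tert-butyldimethylsilyloxy)pentacos-1-ene-6,8-diol
Product: 19 (4R,6S)-4-[(2S)-2-(tert-butyldimethylsilyloxy)pent-4-en-1-yl]-6-[(2R)-2-(tert-butyldimethylsilyloxy)heptadecyl]-2,2-dimethyl-1,3-dioxane
Conditions: Me2C(OMe)2, PPTS (cat.), CH2Cl2, rt
Reagents that add atoms: 2,2-dimethoxypropane, COC(C)(C)OC
Why: Acid-catalysed acetal exchange closes the six-membered acetonide on the only two free hydroxyls, the syn-diol giving the chair with both chains equatorial, and PPTS is too mild to cleave the secondary TBS ethers.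

Step 11
Reactants: 19 the 7,9-acetonide of 18
Product: 21 (3R)-3-(tert-butyldimethylsilyloxy)-4-{(4R,6S)-6-[(2R)-2-(tert-butyldimethylsilyloxy)heptadecyl]-2,2-dimethyl-1,3-dioxan-4-yl}butanal, via ozonide 20 (not isolated)
Conditions: O3, CH2Cl2, −78 °C; then PPh3, −78 °C → rt
Reagents that add atoms: ozone, [O-][O+]=O
Why: Ozonolysis with reductive work-up cleaves the only C=C bond to the C3 aldehyde and formaldehyde, and silyl ethers and the acetonide are inert to ozone at low temperature.

Step 12
Reactants: 21 the C3 aldehyde; 22 methyl bis(2,2,2-trifluoroethyl)phosphonoacetate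
Product: 24 methyl (2Z,5S)-5-(tert-butyldimethylsilyloxy)-6-{(4R,6S)-6-[(2R)-2-(tert-butyldimethylsilyloxy)heptadecyl]-2,2-dimethyl-1,3-dioxan-4-yl}hex-2-enoate, via potassium phosphonate carbanion 23 (not isolated)
Conditions: 22, KN(SiMe3)2, 18-crown-6, THF, −78 °C; then 21
Reagents that add atoms: none
Why: Still–Gennari modification of the Horner–Wadsworth–Emmons reaction: the electron-poor trifluoroethyl phosphonate with a dissociated potassium counter-ion makes elimination faster than equilibration of the adducts, which should give the (Z)-enoate, and the low temperature guards the β-silyloxy aldehyde against elimination.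

Step 13
Reactants: 24 the (Z)-enoate
Product: 26 (6S)-6-[(2R,4R,6R)-2,4,6-trihydroxyhenicosyl]-5,6-dihydro-2H-pyran-2-one, via tetrahydroxy ester 25 (not isolated)
Conditions: 48% aq. HF, MeCN/CH2Cl2, 0 °C → rt
Reagents that add atoms: none
Why: Aqueous HF cleaves both silyl ethers and hydrolyses the acetonide, and in the tetrol 25 only the C5 hydroxyl can reach the ester carbonyl across the Z double bond through a six-membered transition state, so acid-catalysed transesterification (lactonisation) closes the δ-lactone without touching any stereocentre.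

**Compound list**
1 | (S)-epichlorohydrin | ClC[C@@H]1CO1 | starting material
2 | vinylmagnesium bromide | C=C[Mg]Br | starting material
3 | (S)-1-chloropent-4-en-2-ol | ClC[C@@H](O)CC=C | intermediate
4 | (S)-2-allyloxirane | C=CC[C@H]1CO1 | intermediate
5 | tetradecylmagnesium chloride | CCCCCCCCCCCCCC[Mg]Cl | starting material
6 | (R)-nonadec-1-en-4-ol | CCCCCCCCCCCCCCC[C@@H](O)CC=C | intermediate
7 | (2S,4R)-1,2-bis(pinacolatoboryl)nonadecan-4-ol | CCCCCCCCCCCCCCC[C@@H](O)C[C@@H](B1OC(C)(C)C(C)(C)O1)CB1OC(C)(C)C(C)(C)O1 | intermediate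
8 | tert-butyl{[(2S,4R)-1,2-bis(pinacolatoboryl)nonadecan-4-yl]oxy}dimethylsilane | CCCCCCCCCCCCCCC[C@@H](O[Si](C)(C)C(C)(C)C)C[C@@H](B1OC(C)(C)C(C)(C)O1)CB1OC(C)(C)C(C)(C)O1 | intermediate
9 | (chloromethyl)isopropoxydimethylsilane | CC(C)O[Si](C)(C)CCl | starting material
10 | [(isopropoxy)dimethylsilyl]methylmagnesium chloride | CC(C)O[Si](C)(C)C[Mg]Cl | intermediate
11 | (S)-1-[isopropoxy(dimethyl)silyl]hex-5-en-3-ol | CC(C)O[Si](C)(C)CC[C@@H](O)CC=C | intermediate
12 | (S)-hex-5-ene-1,3-diol | OCC[C@@H](O)CC=C | intermediate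
13 | (S)-3-hydroxyhex-5-en-1-yl 2,4,6-triisopropylbenzoate | CC(C)c1cc(C(C)C)c(C(=O)OCC[C@@H](O)CC=C)c(C(C)C)c1 | intermediate
14 | (S)-3-(tert-butyldimethylsilyloxy)hex-5-en-1-yl 2,4,6-triisopropylbenzoate | CC(C)c1cc(C(C)C)c(C(=O)OCC[C@@H](O[Si](C)(C)C(C)(C)C)CC=C)c(C(C)C)c1 | intermediate
15 | (1R,3S)-3-(tert-butyldimethylsilyloxy)-1-lithiohex-5-en-1-yl 2,4,6-triisopropylbenzoate ((+)-sparteine complex) | CC(C)c1cc(C(C)C)c(C(=O)O[C@H]([Li])C[C@@H](O[Si](C)(C)C(C)(C)C)CC=C)c(C(C)C)c1 | intermediate
16 | lithium boronate complex of 15 at the primary (C8) boron of 8 | [Li+].CCCCCCCCCCCCCCC[C@@H](O[Si](C)(C)C(C)(C)C)C[C@@H](B1OC(C)(C)C(C)(C)O1)C[B-]1(OC(C)(C)C(C)(C)O1)[C@@H](OC(=O)c1c(C(C)C)cc(C(C)C)cc1C(C)C)C[C@@H](O[Si](C)(C)C(C)(C)C)CC=C | intermediate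
17 | (4R,6R,8S,10R)-4,10-bis(tert-butyldimethylsilyloxy)-6,8-bis(pinacolatoboryl)pentacos-1-ene | CCCCCCCCCCCCCCC[C@@H](O[Si](C)(C)C(C)(C)C)C[C@@H](B1OC(C)(C)C(C)(C)O1)C[C@@H](B1OC(C)(C)C(C)(C)O1)C[C@@H](O[Si](C)(C)C(C)(C)C)CC=C | intermediate
18 | (4S,6R,8S,10R)-4,10-bis(tert-butyldimethylsilyloxy)pentacos-1-ene-6,8-diol | CCCCCCCCCCCCCCC[C@@H](O[Si](C)(C)C(C)(C)C)C[C@@H](O)C[C@@H](O)C[C@@H](O[Si](C)(C)C(C)(C)C)CC=C | intermediate
19 | (4R,6S)-4-[(2S)-2-(tert-butyldimethylsilyloxy)pent-4-en-1-yl]-6-[(2R)-2-(tert-butyldimethylsilyloxy)heptadecyl]-2,2-dimethyl-1,3-dioxane | CCCCCCCCCCCCCCC[C@@H](O[Si](C)(C)C(C)(C)C)C[C@@H]1C[C@H](C[C@@H](O[Si](C)(C)C(C)(C)C)CC=C)OC(C)(C)O1 | intermediate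
20 | ozonide (1,2,4-trioxolane) of 19, undefined at the new ring carbon | CCCCCCCCCCCCCCC[C@@H](O[Si](C)(C)C(C)(C)C)C[C@@H]1C[C@H](C[C@@H](O[Si](C)(C)C(C)(C)C)CC2OCOO2)OC(C)(C)O1 | intermediate
21 | (3R)-3-(tert-butyldimethylsilyloxy)-4-{(4R,6S)-6-[(2R)-2-(tert-butyldimethylsilyloxy)heptadecyl]-2,2-dimethyl-1,3-dioxan-4-yl}butanal | CCCCCCCCCCCCCCC[C@@H](O[Si](C)(C)C(C)(C)C)C[C@@H]1C[C@H](C[C@@H](O[Si](C)(C)C(C)(C)C)CC=O)OC(C)(C)O1 | intermediate
22 | methyl bis(2,2,2-trifluoroethyl)phosphonoacetate | COC(=O)CP(=O)(OCC(F)(F)F)OCC(F)(F)F | starting material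
23 | potassium salt of the carbanion of 22 | [K+].COC(=O)[CH-]P(=O)(OCC(F)(F)F)OCC(F)(F)F | intermediate
24 | methyl (2Z,5S)-5-(tert-butyldimethylsilyloxy)-6-{(4R,6S)-6-[(2R)-2-(tert-butyldimethylsilyloxy)heptadecyl]-2,2-dimethyl-1,3-dioxan-4-yl}hex-2-enoate | CCCCCCCCCCCCCCC[C@@H](O[Si](C)(C)C(C)(C)C)C[C@@H]1C[C@H](C[C@@H](O[Si](C)(C)C(C)(C)C)C/C=C\C(=O)OC)OC(C)(C)O1 | intermediate
25 | methyl (2Z)-5,7,9,11-tetrahydroxyhexacos-2-enoate, all-syn, centres as in 26 | CCCCCCCCCCCCCCC[C@@H](O)C[C@@H](O)C[C@@H](O)C[C@@H](O)C/C=C\C(=O)OC | intermediate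
26 | (6S)-6-[(2R,4R,6R)-2,4,6-trihydroxyhenicosyl]-5,6-dihydro-2H-pyran-2-one | CCCCCCCCCCCCCCC[C@@H](O)C[C@@H](O)C[C@@H](O)C[C@@H]1CC=CC(=O)O1 | target

**Count**
Total steps: 13. Longest linear sequence: 10 steps from (S)-epichlorohydrin (steps 1, 2, then 3–5 or 6–8, then 9–13).

**Steps most likely to fail**

Step 9. The deprotonation of 14 may be slow or poorly face-selective if (+)-sparteine and the resident C5 centre are mismatched. The carbenoid may be captured in part by the secondary boron, and the 1,2-shift may lag behind reversal of boronate formation.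
- The fallback makes the same C7–C8 bond with reversed logic. C7 acts as an acyl-anion equivalent and C8 as the terminal carbon of an epoxide (strain release), in a one-flask silyl-dithiane linchpin coupling with 1,4-Brook rearrangement. It sets out from 6 and 4 and comes back at 18.
- Alcohol 6 is converted with Boc2O and DMAP into tert-butyl (R)-nonadec-1-en-4-yl carbonate F1. IBr in toluene at −85 °C closes the cis-configured cyclic iodocarbonate F2 (syn-selective iodocarbonate cyclisation, C9–O set from C11). K2CO3 in MeOH gives the syn-epoxy alcohol F3, and TBSCl/imidazole gives the epoxide silyl ether F4.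
- Commercial 2-(tert-butyldimethylsilyl)-1,3-dithiane is lithiated (t-BuLi, Et2O, −78 → −45 °C) and opens 4 at its terminal carbon. Addition of F4 in Et2O/HMPA then triggers silyl migration from carbon to the C5 alkoxide. The regenerated dithiane anion opens F4 at C8 to give the dithiane adduct F5, with C5–OTBS and a free C9–OH.
- MeI/CaCO3 in aqueous MeCN unmasks the β-hydroxy ketone F6. Narasaka–Prasad reduction (Et2BOMe, NaBH4, THF/MeOH, −78 °C), with hydride delivered to the boron chelate of C9–O and C7=O, should give the 7,9-syn diol 18.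

Step 4. Facial selectivity of the substrate-directed diboration may be insufficient for an unbranched terminal alkene, and undirected background diboration or partial protodeboronation in the methanolic medium may erode it further.
- The fallback replaces substrate control by catalyst control. It sets out from 6 and comes back at 8.
- Alcohol 6 is silylated first (TBSCl, imidazole, DMF) to (R)-tert-butyldimethyl(nonadec-1-en-4-yloxy)silane F7.
- The alkene is then diborated enantioselectively with B2pin2, Pt(dba)3 and a TADDOL-derived phenylphosphonite ligand in THF at 60 °C. The ligand enantiomer is chosen to deliver the (2S) C–B centre, which gives 8 directly.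

Step 13. During the acid exposure needed to cleave two secondary silyl ethers, the liberated C7 hydroxyl may add in conjugate fashion to the newly formed unsaturated lactone (intramolecular oxa-Michael closure). Lactonisation may also stall before the acetonide is gone.
- The fallback stages the unmasking so that the lactone forms while O7 and O9 are still tied up. It sets out from 24 and comes back at 26.
- HF·pyridine buffered with pyridine in THF cleaves only the silyl ethers, and the free C5 hydroxyl lactonises onto the Z-ester to give the 7,9-O-isopropylidene derivative of the target F8.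
- A short, mild hydrolysis (80% aq. AcOH, rt) then removes the acetonide to give 26.

**Further compounds**
F1 | step 9 | tert-butyl (R)-nonadec-1-en-4-yl carbonate | CCCCCCCCCCCCCCC[C@@H](OC(=O)OC(C)(C)C)CC=C
F2 | step 9 | (4R,6R)-4-(iodomethyl)-6-pentadecyl-1,3-dioxan-2-one | CCCCCCCCCCCCCCC[C@@H]1C[C@H](CI)OC(=O)O1
F3 | step 9 | (2R)-1-[(2R)-oxiran-2-yl]heptadecan-2-ol | CCCCCCCCCCCCCCC[C@@H](O)C[C@@H]1CO1
F4 | step 9 | tert-butyldimethyl({(2R)-1-[(2R)-oxiran-2-yl]heptadecan-2-yl}oxy)silane | CCCCCCCCCCCCCCC[C@@H](O[Si](C)(C)C(C)(C)C)C[C@@H]1CO1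
F5 | step 9 | C7 1,3-dithiane with C5–OTBS, C9–OH and C11–OTBS, centres as in 18 | CCCCCCCCCCCCCCC[C@@H](O[Si](C)(C)C(C)(C)C)C[C@@H](O)CC1(C[C@@H](O[Si](C)(C)C(C)(C)C)CC=C)SCCCS1
F6 | step 9 | C7 ketone with C5–OTBS, C9–OH and C11–OTBS, centres as in 18 | CCCCCCCCCCCCCCC[C@@H](O[Si](C)(C)C(C)(C)C)C[C@@H](O)CC(=O)C[C@@H](O[Si](C)(C)C(C)(C)C)CC=C
F7 | step 4 | (R)-tert-butyldimethyl(nonadec-1-en-4-yloxy)silane | CCCCCCCCCCCCCCC[C@@H](O[Si](C)(C)C(C)(C)C)CC=C
F8 | step 13 | 7,9-O-isopropylidene derivative of 26 | CCCCCCCCCCCCCCC[C@@H](O)C[C@@H]1C[C@H](C[C@@H]2CC=CC(=O)O2)OC(C)(C)O1
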